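**Assumption:** labdane numbering is used throughout. The SMILES is read as (5S,6S,8S,9R,10S,13R), that is 6β-acetoxy-9α,13:15,16-diepoxylabd-14-en-7-one with an 8α-methyl group (pregaleopsin skeleton).

## Retrosynthetic overview
1. The target comes from a 7-acetoxy-7-en-6-one by α-face hydride delivery at C6 and an acetyl shift from O7 to O6. This sets C6 and C8.
2. Both spiro rings form in one flask from a tetraene and two O2. A ring B 6,9-endoperoxide frees the 9α-OH, and a side-chain 15,16-endoperoxide opens to the 16-hydroxy-13-en-15-al. The oxolane ring (O9–C13) closes first and the furanoid ring (O16–C15) second, followed by loss of water. This is the order and oxidation level presumed for the biosynthesis from labd-13-ene-9,15,16-triol.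
3. The tetraene comes from labda-8,13(16),14-trien-7-one. That enone comes from a vinylogous β-keto ester and a sulfolene-masked isoprenyl bromide (C11–C12 bond), with later loss of CO2 and SO2.
4. Rings A and B (C5, C10) are not built. They come from (+)-sclareolide.

## Route

Step 1
Reactants: 1 3-methyl-2,5-dihydrothiophene 1,1-dioxide
Product: 2 3-(bromomethyl)-2,5-dihydrothiophene 1,1-dioxide
Conditions: NBS (1.0 equiv), (BzO)2 (2 mol %), PhCF3, reflux
Reagents that add atoms: N-bromosuccinimide O=C1CCC(=O)N1Br
Why: In this Wohl–Ziegler allylic bromination the bromine atom abstracts the electron-richer methyl hydrogens rather than the ring CH2 hydrogens deactivated by the sulfone, and no stereocentre is formed.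

Step 2
Reactants: 3 (+)-sclareolide
Product: 4 methyl 13,14,15,16-tetranorlabd-8-en-12-oate
Conditions: conc. H2SO4 (0.5 equiv), MeOH, reflux, 24 h
Reagents that add atoms: methanol CO
Why: Acid-catalysed lactone methanolysis, E1 dehydration and alkene equilibration funnel to the thermodynamically favoured tetrasubstituted C8=C9 alkene, while C5 and C10 are carried over unchanged from the chiral pool.

Step 3
Reactants: 4 methyl 13,14,15,16-tetranorlabd-8-en-12-oate
Product: 5 methyl 7-oxo-13,14,15,16-tetranorlabd-8-en-12-oate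
Conditions: Rh2(cap)4 (dirhodium tetracaprolactamate, 1 mol %), 70% aq t-BuOOH (6 equiv), ClCH2CH2Cl, 40 °C
Reagents that add atoms: tert-butyl hydroperoxide CC(C)(C)OO
Why: In this radical allylic oxidation the electrophilic t-BuOO radical abstracts the ring C7–H in preference to the ester-deactivated C11–H and the primary C17–H, and the mixed peroxide collapses to the 8-en-7-one.

Step 4
Reactants: 5 methyl 7-oxo-13,14,15,16-tetranorlabd-8-en-12-oate; 2 3-(bromomethyl)-2,5-dihydrothiophene 1,1-dioxide
Product: 7 methyl 11-[(1,1-dioxo-2,5-dihydrothiophen-3-yl)methyl]-7-oxo-13,14,15,16-tetranorlabd-8-en-12-oate, via sodium dienolate 6 (not isolated)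
Conditions: NaH (1.05 equiv), THF/DMF 4:1, 0 °C; then 2 (1.1 equiv), 0 °C to rt
Reagents that add atoms: none
Why: In this alkylation of a vinylogous β-keto ester (Hagemann's ester type) the soft delocalised anion takes the allylic bromide at C11, because the other carbon site C8 already bears a methyl group and would become quaternary next to C9 and C10; the new C11 stereocentre (epimer mixture) is erased in step 5.

Step 5
Reactants: 7 methyl 11-[(1,1-dioxo-2,5-dihydrothiophen-3-yl)methyl]-7-oxo-13,14,15,16-tetranorlabd-8-en-12-oate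
Product: 9 labda-8,13(16),14-trien-7-one, via diene ester 8 (not isolated)
Conditions: LiCl (3 equiv), H2O (3 equiv), BHT (1 mol %), DMSO, 150 °C, N2 sparge, 3 h
Reagents that add atoms: none
Why: Cheletropic SO2 extrusion from the 3-sulfolene and Krapcho demethoxycarbonylation (feasible because the carbanion is the vinylogous enolate of the enone) both run at this temperature, so one heating releases the 2-substituted butadiene, removes the activating ester and returns the conjugated tetrasubstituted enone.

Step 6
Reactants: 9 labda-8,13(16),14-trien-7-one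
Product: 11 labda-6,8,13(16),14-tetraen-7-yl acetate, via lithium dienolate 10 (not isolated)
Conditions: LiN(iPr)2 (1.1 equiv), THF, −78 °C, 45 min; Ac2O (2 equiv), −78 to 0 °C
Reagents that add atoms: acetic anhydride CC(=O)OC(C)=O
Why: Kinetic α′-deprotonation of the enone at C6 and O-acetylation of the cross-conjugated lithium dienolate (House enol acetate synthesis) give the homoannular 6,8-diene without touching the γ-position C11 or the side-chain diene.

Step 7
Reactants: 11 labda-6,8,13(16),14-tetraen-7-yl acetate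
Product: 15 (13R)-7-acetoxy-9α,13:15,16-diepoxy-15-hydroxylabd-7-en-6-one, via bis-endoperoxide 12 (not isolated), via hydroxy enal 13 (not isolated), via oxolane aldehyde 14 (not isolated)
Conditions: O2, tetraphenylporphyrin (0.5 mol %), white LED, CH2Cl2, 0 °C; then Ar purge, Et3N (3 equiv), 0 °C; then DBU (0.2 equiv), 0 °C to rt
Reagents that add atoms: dioxygen O=O
Why: Proposed new method: two singlet-oxygen [4+2] cycloadditions take place, on ring B from the α face opposite the C10 and C4β methyl groups as with ergosterol-type dienes (fixing 9α-O), and on the side chain as in the known conversion of 2-alkylbutadienes into 3,6-dihydro-1,2-dioxines; two amine-induced Kornblum–DeLaMare openings follow, in which loss of H6 gives the 6-ketone and frees 9α-OH and loss of the less hindered H15 gives the (Z)-16-hydroxy-13-en-15-al; the 9α-OH then adds 5-exo to C13 (an oxa-Michael addition known for 9-hydroxylabdane butenolides) and 16-OH closes on C15, which is the ring order of the presumed biosynthesis; C13 is set kinetically as R because the flat C14H= arm sits on the crowded C1/C20 flank and the larger C16H2OH arm on the open C8 flank, and lactol formation removes the aldehyde needed for retro-addition.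

Step 8
Reactants: 15 (13R)-7-acetoxy-9α,13:15,16-diepoxy-15-hydroxylabd-7-en-6-one
Product: 17 (13R)-7-acetoxy-9α,13:15,16-diepoxylabda-7,14-dien-6-one, via lactol mesylate 16 (not isolated)
Conditions: MsCl (1.5 equiv), Et3N (5 equiv), CH2Cl2, −20 °C to rt; Et3N-washed SiO2
Reagents that add atoms: none
Why: Mesylation of the anomeric hydroxyl and amine-induced loss of methanesulfonate (glycal-type lactol dehydration) can place the double bond only at C14=C15 because C13 is quaternary, and the basic medium protects the acid-labile spiro enol ether.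

Step 9
Reactants: 17 (13R)-7-acetoxy-9α,13:15,16-diepoxylabda-7,14-dien-6-one
Product: 20 (13R)-6β-acetoxy-9α,13:15,16-diepoxylabd-14-en-7-one (CNP0224709.1), via lithium 6β-alkoxide 18 (not isolated), via lithium enolate 19 (not isolated)
Conditions: Li[HB(sBu)3] (1.05 equiv), THF, −78 °C, then −40 °C, 1 h; AcOH (1.2 equiv), −78 °C; pH 7 buffer; Et3N-washed SiO2
Reagents that add atoms: none
Why: Proposed new method: the bulky hydride attacks the 6-ketone 1,2 from the open α face (the β face is blocked by the C4β and C10 methyl groups, and 1,4-addition by the fully substituted C8) to give the 6β-alkoxide; this alkoxide takes the acetyl group from the neighbouring enol acetate through a five-membered orthoester, driven by release of an enolate, so C7 stays masked as its lithium enolate until the cold quench; axial β-protonation at C8 then gives the equatorial 8α-methyl, which is also the thermodynamic epimer; the closest known reactions are α-face hydride reduction of 6-oxolabdanes to 6β-ols and base-induced 1,2-acyl migration in vicinal diol monoesters.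

**Stereocentres:** C5 and C10 come from 3. The trans ring fusion is also the stable one next to the 6-ketone. C9 and C13 are set in step 7, and C6 and C8 in step 9.

## Compound list
1 | 3-methyl-2,5-dihydrothiophene 1,1-dioxide (3-methylsulfolene) | CC1=CCS(=O)(=O)C1 | starting material
2 | 3-(bromomethyl)-2,5-dihydrothiophene 1,1-dioxide | BrCC1=CCS(=O)(=O)C1 | intermediate
3 | (+)-sclareolide, (3aR,5aS,9aS,9bR)-3a,6,6,9a-tetramethyldecahydronaphtho[2,1-b]furan-2(1H)-one | C1C[C@@]3(C)OC(=O)C[C@@H]3[C@@]2(C)CCCC(C)(C)[C@H]12 | starting material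
4 | methyl 13,14,15,16-tetranorlabd-8-en-12-oate (CH2CO2Me on C9, C8=C9) | C1CC(C)=C(CC(=O)OC)[C@@]2(C)CCCC(C)(C)[C@H]12 | intermediate
5 | methyl 7-oxo-13,14,15,16-tetranorlabd-8-en-12-oate | C1C(=O)C(C)=C(CC(=O)OC)[C@@]2(C)CCCC(C)(C)[C@H]12 | intermediate
6 | sodium dienolate of 5 (O7–C7=C8–C9=C11) | C1C([O-])=C(C)C(=CC(=O)OC)[C@@]2(C)CCCC(C)(C)[C@H]12.[Na+] | intermediate
7 | methyl 11-[(1,1-dioxo-2,5-dihydrothiophen-3-yl)methyl]-7-oxo-13,14,15,16-tetranorlabd-8-en-12-oate (C11 epimers) | C1C(=O)C(C)=C(C(CC3=CCS(=O)(=O)C3)C(=O)OC)[C@@]2(C)CCCC(C)(C)[C@H]12 | intermediate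
8 | 11-methoxycarbonyllabda-8,13(16),14-trien-7-one (C11 epimers) | C1C(=O)C(C)=C(C(CC(=C)C=C)C(=O)OC)[C@@]2(C)CCCC(C)(C)[C@H]12 | intermediate
9 | labda-8,13(16),14-trien-7-one | C1C(=O)C(C)=C(CCC(=C)C=C)[C@@]2(C)CCCC(C)(C)[C@H]12 | intermediate
10 | lithium labda-6,8,13(16),14-tetraen-7-olate | C1=C([O-])C(C)=C(CCC(=C)C=C)[C@@]2(C)CCCC(C)(C)[C@H]12.[Li+] | intermediate
11 | labda-6,8,13(16),14-tetraen-7-yl acetate | C1=C(OC(C)=O)C(C)=C(CCC(=C)C=C)[C@@]2(C)CCCC(C)(C)[C@H]12 | intermediate
12 | 7-acetoxy-6α,9α:15,16-bis(epidioxy)labda-7,13-diene | CC(=O)OC1=C(C)[C@@]2(CCC3=CCOOC3)OO[C@@H]1[C@H]1C(C)(C)CCC[C@@]12C | intermediate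
13 | (13Z)-7-acetoxy-9α,16-dihydroxy-6-oxolabda-7,13-dien-15-al | CC(=O)OC1=C(C)[C@](O)(CC/C(CO)=C/C=O)[C@@]2(C)CCCC(C)(C)[C@@H]2C1=O | intermediate
14 | (13R)-7-acetoxy-9α,13-epoxy-16-hydroxy-6-oxolabd-7-en-15-al | CC(=O)OC1=C(C)[C@]3(CC[C@](CO)(CC=O)O3)[C@@]2(C)CCCC(C)(C)[C@@H]2C1=O | intermediate
15 | (13R)-7-acetoxy-9α,13:15,16-diepoxy-15-hydroxylabd-7-en-6-one (C15 anomers) | CC(=O)OC1=C(C)[C@]3(CC[C@]4(CC(O)OC4)O3)[C@@]2(C)CCCC(C)(C)[C@@H]2C1=O | intermediate
16 | 15-O-methanesulfonate of 15 | CC(=O)OC1=C(C)[C@]3(CC[C@]4(CC(OS(C)(=O)=O)OC4)O3)[C@@]2(C)CCCC(C)(C)[C@@H]2C1=O | intermediate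
17 | (13R)-7-acetoxy-9α,13:15,16-diepoxylabda-7,14-dien-6-one | CC(=O)OC1=C(C)[C@]3(CC[C@]4(C=COC4)O3)[C@@]2(C)CCCC(C)(C)[C@@H]2C1=O | intermediate
18 | lithium (13R)-7-acetoxy-9α,13:15,16-diepoxylabda-7,14-dien-6β-olate | CC(=O)OC1=C(C)[C@]3(CC[C@]4(C=COC4)O3)[C@@]2(C)CCCC(C)(C)[C@@H]2[C@@H]1[O-].[Li+] | intermediate
19 | lithium (13R)-6β-acetoxy-9α,13:15,16-diepoxylabda-7,14-dien-7-olate | CC(=O)O[C@@H]1C([O-])=C(C)[C@]2(CC[C@]3(C=COC3)O2)[C@@]2(C)CCCC(C)(C)[C@H]12.[Li+] | intermediate
20 | (13R)-6β-acetoxy-9α,13:15,16-diepoxylabd-14-en-7-one (CNP0224709.1) | CC(=O)O[C@@H]1C(=O)[C@@H](C)[C@]2(CC[C@]3(C=COC3)O2)[C@@]2(C)CCCC(C)(C)[C@H]12 | target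

## Step count and risks
Total step count: 9.
Longest linear sequence: 8 (3 to 20, steps 2 to 9).

**Step 7 (the oxygenation and double ring closure).** The hydroxy enal may drain to the furan or to the 1,4-dialdehyde. The enol acetate may be lost to base. The C13 selectivity rests on a small steric difference. The fallback separates the two ring closures and puts C13 under ligand control.
- It sets out from 9. mCPBA epoxidises the more substituted C13=C16 bond of the diene to give 13,16-epoxylabda-8,14-dien-7-one F4 (both C13 epimers).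
- Enolisation and acetylation as in step 6 give 13,16-epoxylabda-6,8,14-trien-7-yl acetate F5.
- Photooxygenation of ring B alone followed by Et3N gives 7-acetoxy-9α-hydroxy-13,16-epoxylabda-7,14-dien-6-one F6.
- Zerovalent palladium (Pd2(dba)3·CHCl3 with a DACH-phenyl Trost ligand) ionises either epoxide epimer to the same π-allyl species, the metal-bound counterpart of the biosynthetic C13 allyl cation. The 9α-OH then closes on C13 to give (13R)-7-acetoxy-9α,13-epoxy-16-hydroxylabda-7,14-dien-6-one F7.
- A nitrite-modified aldehyde-selective Wacker oxidation (PdCl2(PhCN)2, CuCl2, AgNO2, O2, t-BuOH/MeNO2) of the vinyl group next to quaternary C13 gives the C15 aldehyde. This closes with 16-OH, and the route is rejoined at 15.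

**Step 9 (reduction with acetyl shift).** The hydride may attack the enol acetate first, or the enolate may expel O9. The fallback gives up the internal acyl transfer.
- It sets out from 17. Excess LiAlH4 in THF at −78 °C cleaves the enol acetate to an aluminium enolate that cannot be reduced further, and reduces the 6-ketone from the α face.
- A buffered quench gives (13R)-6β-hydroxy-9α,13:15,16-diepoxylabd-14-en-7-one F8.
- Ac2O, DMAP and pyridine then acetylate the axial hydroxyl, and the route is rejoined at 20.

**Step 4 (site of alkylation).** Attack through C8 or oxygen would be a dead end. The fallback makes the C12–C13 bond by cross-coupling instead of enolate chemistry.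
- It sets out from 5. LiAlH4 reduces the ester and the enone carbonyl to 13,14,15,16-tetranorlabd-8-ene-7,12-diol F1.
- TsCl in pyridine at 0 °C sulfonylates only the primary hydroxyl to give 7-hydroxy-13,14,15,16-tetranorlabd-8-en-12-yl 4-methylbenzenesulfonate F2.
- Li2CuCl4-catalysed coupling with buta-1,3-dien-2-ylmagnesium chloride (from chloroprene, with one extra equivalent for the free hydroxyl) gives labda-8,13(16),14-trien-7-ol F3.
- MnO2 oxidises the allylic alcohol, and the route is rejoined at 9.

## Further compounds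
F1 | step 4 | 13,14,15,16-tetranorlabd-8-ene-7,12-diol | C1C(O)C(C)=C(CCO)[C@@]2(C)CCCC(C)(C)[C@H]12
F2 | step 4 | 7-hydroxy-13,14,15,16-tetranorlabd-8-en-12-yl 4-methylbenzenesulfonate | C1C(O)C(C)=C(CCOS(=O)(=O)c3ccc(C)cc3)[C@@]2(C)CCCC(C)(C)[C@H]12
F3 | step 4 | labda-8,13(16),14-trien-7-ol | C1C(O)C(C)=C(CCC(=C)C=C)[C@@]2(C)CCCC(C)(C)[C@H]12
F4 | step 7 | 13,16-epoxylabda-8,14-dien-7-one | C1C(=O)C(C)=C(CCC3(CO3)C=C)[C@@]2(C)CCCC(C)(C)[C@H]12
F5 | step 7 | 13,16-epoxylabda-6,8,14-trien-7-yl acetate | C1=C(OC(C)=O)C(C)=C(CCC3(CO3)C=C)[C@@]2(C)CCCC(C)(C)[C@H]12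
F6 | step 7 | 7-acetoxy-9α-hydroxy-13,16-epoxylabda-7,14-dien-6-one | CC(=O)OC1=C(C)[C@](O)(CCC3(CO3)C=C)[C@@]2(C)CCCC(C)(C)[C@@H]2C1=O
F7 | step 7 | (13R)-7-acetoxy-9α,13-epoxy-16-hydroxylabda-7,14-dien-6-one | CC(=O)OC1=C(C)[C@]3(CC[C@](CO)(C=C)O3)[C@@]2(C)CCCC(C)(C)[C@@H]2C1=O
F8 | step 9 | (13R)-6β-hydroxy-9α,13:15,16-diepoxylabd-14-en-7-one | O[C@@H]1C(=O)[C@@H](C)[C@]2(CC[C@]3(C=COC3)O2)[C@@]2(C)CCCC(C)(C)[C@H]12
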